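If we want the most target from one charge, each flask poses two questions: what share of the starting material goes to target, and does the run last long enough to use it up?

    2 starting material → side product B (k1 = 0.00210 L mol⁻¹ h⁻¹, Ea1 = 75.0 kJ mol⁻¹)
    starting material → side product A (k2 = 1.28 × 10⁻⁴ h⁻¹, Ea2 = 93.0 kJ mol⁻¹)
    crystals ⇌ target, rate k3*(cs3 - [target]) while solid is left; crystals form when [target] > cs3 (cs3 = 0.15 M, k3 = 0.253 h⁻¹)
    starting material + coupling partner → target (k4 = 0.00795 L mol⁻¹ h⁻¹, Ea4 = 58.0 kJ mol⁻¹)
    (constants at −20 °C)

all flasks: starting material 2.0 M; coupling partner 0.700 equiv; time 3.0 d

|  | temperature |
|---|---|
| oak | 20 °C |
| maple | −20 °C |
| cedar | 40 °C |
| elm | 0 °C |

- a species is counted by the starting material in it: one side product B counts as two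
- amounts and yields of target count crystals too
- for a step with 2 of a species take k times the square, and two of it per event
- given per volume of solution although it is solid: crystals
- constants are those at −20 °C; use the activation energies for any other temperature

* the flask with the highest amount of target, in percent of the starting material charged ("all alike" if they lie within 1.5 percentage points) (oak / maple / cedar / elm / all alike)
* final target, as a percentage of the starting material charged, in oak
* final target, as a percentage of the starting material charged, in maple
* final target, as a percentage of the starting material charged, in cedar
* final target, as a percentage of the starting material charged, in elm

We begin with time. Starting material leaves by three routes, and its loss per unit of its own concentration is a sum of three terms: 2 times the constant of the step to side product B times c(starting material), the constant of the step to target times c(coupling partner), and the constant of the step to side product A. The inverse of this sum at the charge, with each constant carried to the flask's temperature by its activation energy, we call the starting lifetime τ. It is 0.0948 h in cedar, 0.618 h in oak, 4.97 h in elm and 50.9 h in maple, against a run of 72 h, so cedar stands on the fastest rung. Treating the loss as roughly second order, we take the fraction left after a time t as τ/(τ+t). Hardly any then remains in oak, and less in cedar, while elm keeps 6.46% and maple 41.4%.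

Now the share. The target made per starting material used is the mean of the momentary share going to target, the instantaneous selectivity. This share moves during a run: in cedar the step to target at first uses 0.28 of what the step to side product B uses, so coupling partner falls more slowly than starting material. We replace the curve by one point, where half the charge is used: c(starting material) stands at half its charge, and c(coupling partner) is lowered by the starting share times that half. In cedar this gives 29.3%, and this fraction, the half-way share, is our stand-in for the mean. It is 38.7% in oak, 49.4% in elm and 60.5% in maple, the best share. The step to side product B carries 17.0 kJ mol⁻¹ more activation energy than the step to target, so cold favours target. Multiplying share by fraction used, elm gives 46.2% and maple 35.5%, while oak and cedar stay near their shares. We commit to elm: maple has the better share, but by this reckoning more of its charge stays unused.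

The forecast also names elm, with 41.8% in oak, 35.3% in maple, 32.3% in cedar and 50.3% in elm, the last above our figure. It sets the crystals aside: “nothing consumes target, so it does not affect the yield”.

The simulation gives 41.8% in oak, 35.3% in maple, 32.4% in cedar and 50.2% in elm, so elm leads, as forecast. Cedar's half-way share of 29.3% lies 3 percentage points below its result. Kept for 30.0 d, maple reaches 59.4% and elm 52.1%, so a run that long reverses the forecast's choice. Cedar repeated at 65 °C has a starting lifetime of 0.0118 h and a half-way share of 20.0%, and that flask ends with 22.4% target.

Its constants belong to no real substance; what happens was integrated by code.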